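**Retrosynthetic overview**
- The route rests on ring A, the phloroglucinol ring that bears the 2-methylbutanoyl group. It is read as the folded form of a 3,5,7-trioxo ester: chain C1–C6 are the ring carbons, C2 carries the prenyl group, C4 the bridge methine, and C7 is the side-chain carbonyl.
- The last C–C bond made is C6→C1, a Claisen closure between the acyl-bearing carbon and the hydroxyl-bearing carbon next to the prenyl carbon. Ring A is the only ring formed; ring B comes from phloroglucinol.
- The trioxo ester is assembled by γ-acetylation (C4–C5) of a 2-prenyl β-keto ester, then terminal acylation (C6–C7) of the resulting 3,5-dioxo ester with the Weinreb amide of (R)-2-methylbutanoic acid.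
- The β-keto ester comes from a 3-aryl nonanoic acid (C2–C3 by malonate homologation, then C2 prenylation). Its benzylic stereocentre, the later bridge, is set first by an iminium-catalysed Friedel–Crafts addition of the ring B acylphloroglucinol to (E)-8-methylnon-2-enal.
- Ring B is carried as its tris(methoxymethyl) ether and is unmasked in the last step.

Key step: step 13

Remarks on the chemistry:
- Ar stands for ring B as its tris(MOM) ether: 2,4,6-tris(methoxymethoxy)-3-(3-methylbut-2-en-1-yl)-5-(2-methylpropanoyl)phenyl.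
- The lactol from the Friedel–Crafts step is expected as an equilibrating mixture of anomers and of the regioisomer closed on the other flanking hydroxyl. It is drawn as one isomer; all forms converge in the next step.
- The chain compounds that are stereogenic at C2 and C4 are carried as epimer and enol mixtures, because both carbons become aromatic in the key step.
- (R)-2-Methylbutanoic acid is taken as the commercial single enantiomer.
- The sense of induction in step 5 is assigned by the usual steric-shielding model for diarylprolinol silyl ether iminium ions.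
- The ring B ketone is an aryl isopropyl ketone flanked by two ortho MOM ethers. Its α-methine should be removed by LDA only slowly at −78 °C, and any enolate formed is tetrasubstituted and should not be acylated by a Weinreb amide.

**Step 1**
Reactants: 1 phloroglucinol; 2 isobutyryl chloride
Product: 3 2-methyl-1-(2,4,6-trihydroxyphenyl)propan-1-one
Conditions: AlCl3 (3.5 equiv), PhNO2/CH2Cl2, 0 → 60 °C; ice/aq. HCl
Reagents that add atoms: none
Why: Friedel–Crafts acylation of the very electron-rich arene should stop after one acyl group, because the chelated ketone deactivates the ring.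

**Step 2**
Reactants: 3 2-methyl-1-(2,4,6-trihydroxyphenyl)propan-1-one
Product: 4 2-methyl-1-[2,4,6-trihydroxy-3-(3-methylbut-2-en-1-yl)phenyl]propan-1-one
Conditions: prenyl bromide (0.9 equiv), 10% aq. KOH, 0 °C; then aq. HCl
Reagents that add atoms: prenyl bromide (1-bromo-3-methylbut-2-ene), CC(C)=CCBr
Why: C-alkylation of the phloroglucinolate in water (the solvated oxygens favour attack through carbon) should give the mono-prenyl compound when the bromide is the limiting reagent; the two free ring positions of 3 are equivalent.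

**Step 3**
Reactants: 5 6-methylheptan-1-ol
Product: 6 6-methylheptanal
Conditions: TEMPO (1 mol%), KBr (10 mol%), aq. NaOCl (1.1 equiv), NaHCO3, CH2Cl2/H2O, 0 °C
Reagents that add atoms: none
Why: Anelli oxidation (oxoammonium catalysis) of a primary alcohol should stop at the aldehyde in the buffered two-phase medium.

**Step 4**
Reactants: 6 6-methylheptanal
Product: 7 (2E)-8-methylnon-2-enal
Conditions: Ph3P=CHCHO (1.05 equiv), toluene, 80 °C
Reagents that add atoms: (triphenylphosphoranylidene)acetaldehyde, O=CC=P(c1ccccc1)(c1ccccc1)c1ccccc1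
Why: Wittig olefination with the stabilised formylmethylene ylide should give the (E)-enal, and the near-stoichiometric amount of ylide limits a second homologation.

**Step 5**
Reactants: 4 2-methyl-1-[2,4,6-trihydroxy-3-(3-methylbut-2-en-1-yl)phenyl]propan-1-one; 7 (2E)-8-methylnon-2-enal
Product: 9 1-[(4S)-2,5,7-trihydroxy-8-(3-methylbut-2-en-1-yl)-4-(5-methylhexyl)-3,4-dihydro-2H-chromen-6-yl]-2-methylpropan-1-one (lactol; anomers), via open-chain hydroxy aldehyde 8 (not isolated)
Conditions: (R)-2-[diphenyl(trimethylsilyloxy)methyl]pyrrolidine (20 mol%), PhCO2H (20 mol%), CH2Cl2/THF, 0 °C → rt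
Reagents that add atoms: none
Why: Iminium-catalysed Friedel–Crafts alkylation followed by hemiacetalisation: the only free ring carbon of 4 adds to C3 of the (E)-s-trans iminium ion from the Si face, the face not shielded by the diphenyl(silyloxy)methyl group of the (R)-catalyst, which should set the (S) centre that later becomes the bridge.

**Step 6**
Reactants: 9 1-[(4S)-2,5,7-trihydroxy-8-(3-methylbut-2-en-1-yl)-4-(5-methylhexyl)-3,4-dihydro-2H-chromen-6-yl]-2-methylpropan-1-one (lactol)
Product: 11 (3S)-8-methyl-3-Ar-nonanal, via trisodium triphenoxide 10 (not isolated)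
Conditions: NaH (3.1 equiv), THF/DMF, 0 °C; MOMCl (3.5 equiv), 0 °C → rt
Reagents that add atoms: chloromethyl methyl ether (MOMCl), COCCl
Why: NaH removes the two phenol protons and the lactol proton, the lactol alkoxide opens to the far more stable phenoxide (ring–chain tautomerism) so that the material rests as the trisodium triphenoxide of the open aldehyde, and Williamson-type O-alkylation of the three phenoxides by the hard electrophile MOMCl should then fix the open form; the stereocentre is β to the carbonyl and not acidic.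

**Step 7**
Reactants: 11 (3S)-8-methyl-3-Ar-nonanal
Product: 12 (3S)-8-methyl-3-Ar-nonanoic acid
Conditions: NaClO2 (1.5 equiv), NaH2PO4, 2-methyl-2-butene (20 equiv), t-BuOH/H2O, 0 °C → rt
Reagents that add atoms: sodium chlorite, [Na+].[O-]Cl=O
Why: Pinnick oxidation is selective for the aldehyde; the alkene scavenger should keep hypochlorous acid away from the prenyl group, and the buffered medium is tolerated by aryl MOM ethers.

**Step 8**
Reactants: 12 (3S)-8-methyl-3-Ar-nonanoic acid
Product: 14 methyl (5S)-10-methyl-3-oxo-5-Ar-undecanoate, via acyl imidazole 13 (not isolated)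
Conditions: CDI (1.2 equiv), THF, rt; then KO2CCH2CO2Me (2 equiv), MgCl2 (2.5 equiv), Et3N (3 equiv), MeCN/THF, rt → 45 °C; cold 0.5 M HCl
Reagents that add atoms: potassium methyl malonate, [K+].[O-]C(=O)CC(=O)OC
Why: Masamune–Brooks homologation: the magnesium enolate of the malonate half ester is C-acylated by the acyl imidazole under nearly neutral conditions, and decarboxylation should give the β-keto ester without touching the ring B ketone.

**Step 9**
Reactants: 14 methyl (5S)-10-methyl-3-oxo-5-Ar-undecanoate
Product: 15 methyl (5S)-10-methyl-2-(3-methylbut-2-en-1-yl)-3-oxo-5-Ar-undecanoate (C2 epimers)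
Conditions: prenyl bromide (1.05 equiv), K2CO3 (1.5 equiv), acetone, rt
Reagents that add atoms: prenyl bromide (1-bromo-3-methylbut-2-ene), CC(C)=CCBr
Why: SN2 C-alkylation of the β-keto ester enolate with an allylic bromide should go at C2, the only carbon between two carbonyls; the new centre is formed unselectively and is later lost.

**Step 10**
Reactants: 15 methyl (5S)-10-methyl-2-(3-methylbut-2-en-1-yl)-3-oxo-5-Ar-undecanoate
Product: 17 methyl (5S)-4-acetyl-10-methyl-2-(3-methylbut-2-en-1-yl)-3-oxo-5-Ar-undecanoate (C2/C4 epimers and enols), via dilithium dianion 16 (not isolated)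
Conditions: LiN(i-Pr)2 (LDA, commercial solution, 2.3 equiv), THF, −78 → −20 °C; MeC(O)N(OMe)Me (1.3 equiv), −78 → 0 °C; aq. NH4Cl
Reagents that add atoms: N-methoxy-N-methylacetamide, CC(=O)N(C)OC
Why: γ-Acylation of a β-keto ester dianion: the second deprotonation at C4 gives the more reactive carbanion, which adds to the Weinreb amide, and the chelated adduct survives until work-up so that neither over-addition nor proton transfer from the product should interfere.

**Step 11**
Reactants: 18 (2R)-2-methylbutanoic acid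
Product: 20 (2R)-N-methoxy-N,2-dimethylbutanamide, via acyl imidazole 19 (not isolated)
Conditions: CDI (1.1 equiv), CH2Cl2, 0 °C → rt; MeNHOMe·HCl (1.2 equiv), rt
Reagents that add atoms: N,O-dimethylhydroxylamine hydrochloride, CNOC.Cl
Why: Amide formation through the acyl imidazole is mild enough that the α-stereocentre of the alkyl-branched acid should stay intact.

**Step 12**
Reactants: 17 methyl (5S)-4-acetyl-10-methyl-2-(3-methylbut-2-en-1-yl)-3-oxo-5-Ar-undecanoate; 20 (2R)-N-methoxy-N,2-dimethylbutanamide
Product: 22 methyl (8R)-8-methyl-4-[(1S)-6-methyl-1-Ar-heptyl]-2-(3-methylbut-2-en-1-yl)-3,5,7-trioxodecanoate (C2/C4 epimers and enols), via trilithium trianion 21 (not isolated)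
Conditions: LiN(i-Pr)2 (LDA, 3.2 equiv), THF, −78 → −20 °C; 20 (1.2 equiv), −78 → −20 °C; aq. NH4Cl (pH 5); used without delay
Reagents that add atoms: none
Why: Terminal Claisen acylation of a 3,5-dioxo ester trianion: the third deprotonation at the acetyl methyl (chain C6) gives the least stabilised carbanion, which alone adds to the Weinreb amide, and addition at low temperature without excess base should leave the stereocentre of 20 untouched.

**Step 13**
Reactants: 22 methyl (8R)-8-methyl-4-[(1S)-6-methyl-1-Ar-heptyl]-2-(3-methylbut-2-en-1-yl)-3,5,7-trioxodecanoate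
Product: 24 (2R)-1-{2,4,6-trihydroxy-3-(3-methylbut-2-en-1-yl)-5-[(1S)-6-methyl-1-Ar-heptyl]phenyl}-2-methylbutan-1-one, via acylcyclohexanetrione 23 (not isolated)
Conditions: Mg(OMe)2 (4 equiv), MeOH, rt → 60 °C; cold 0.5 M HCl
Reagents that add atoms: none
Why: Mg(OMe)2 turns the trioxo array into a magnesium-chelated polyenolate in which C6, flanked by the C5 and C7 carbonyls, adds to the ester carbonyl C1; loss of methoxide gives trione 23, and its enolisation to the hexasubstituted phloroglucinol makes the sequence irreversible. The closest known reaction is the magnesium methoxide Claisen cyclisation of 3,5,7-trioxo esters, and of the 4-hydroxy-2-pyrones derived from them, to acylphloroglucinols. Ring A closes by a 6-exo-trig acyl substitution. No stereocentre is created: C2 and C4 become aromatic carbons, the bridge methine carries no acidic hydrogen and keeps its configuration, and the C6 enolate keeps base away from C8–H. The step needs C-acylation at C6 rather than O-acylation to a pyrone or an aldol closure: magnesium binds O5 and O7 and leaves C6 as the nucleophile, and any pyrone is reopened by methoxide. The C2-to-C7 aldol cannot aromatise because C2 carries the prenyl group, and the α-branch hinders C7.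

**Step 14**
Reactants: 24 (2R)-1-{2,4,6-trihydroxy-3-(3-methylbut-2-en-1-yl)-5-[(1S)-6-methyl-1-Ar-heptyl]phenyl}-2-methylbutan-1-one
Product: 25 (2R)-1-[2,4,6-trihydroxy-3-(3-methylbut-2-en-1-yl)-5-{(1R)-6-methyl-1-[2,4,6-trihydroxy-3-(3-methylbut-2-en-1-yl)-5-(2-methylpropanoyl)phenyl]heptyl}phenyl]-2-methylbutan-1-one (CNP0279787.1)
Conditions: 3 M aq. HCl/MeOH (1:5), 35–40 °C
Reagents that add atoms: none
Why: Acid-catalysed acetal cleavage should remove the three aryl MOM ethers, the low temperature being chosen to avoid chroman formation from the ortho-prenyl phenols and acid cleavage of the bridge; the bridge descriptor changes from S to R only because the ring priorities change.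

**Compound list**
1 | phloroglucinol | Oc1cc(O)cc(O)c1 | starting material
2 | isobutyryl chloride | CC(C)C(=O)Cl | starting material
3 | 2-methyl-1-(2,4,6-trihydroxyphenyl)propan-1-one | CC(C)C(=O)c1c(O)cc(O)cc1O | intermediate
4 | 2-methyl-1-[2,4,6-trihydroxy-3-(3-methylbut-2-en-1-yl)phenyl]propan-1-one | CC(C)C(=O)c1c(O)cc(O)c(CC=C(C)C)c1O | intermediate
5 | 6-methylheptan-1-ol | CC(C)CCCCCO | starting material
6 | 6-methylheptanal | CC(C)CCCCC=O | intermediate
7 | (2E)-8-methylnon-2-enal | CC(C)CCCC/C=C/C=O | intermediate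
8 | (3S)-8-methyl-3-[2,4,6-trihydroxy-3-(3-methylbut-2-en-1-yl)-5-(2-methylpropanoyl)phenyl]nonanal (open form, formed in the flask) | O=CC[C@H](CCCCC(C)C)c1c(O)c(CC=C(C)C)c(O)c(C(=O)C(C)C)c1O | intermediate
9 | 1-[(4S)-2,5,7-trihydroxy-8-(3-methylbut-2-en-1-yl)-4-(5-methylhexyl)-3,4-dihydro-2H-chromen-6-yl]-2-methylpropan-1-one (lactol) | OC1C[C@H](CCCCC(C)C)c2c(O)c(C(=O)C(C)C)c(O)c(CC=C(C)C)c2O1 | intermediate
10 | trisodium 2-(2-methylpropanoyl)-4-(3-methylbut-2-en-1-yl)-6-[(3S)-8-methyl-1-oxononan-3-yl]benzene-1,3,5-triolate (triphenoxide of 8, formed in the flask) | [Na+].[Na+].[Na+].O=CC[C@H](CCCCC(C)C)c1c([O-])c(CC=C(C)C)c([O-])c(C(=O)C(C)C)c1[O-] | intermediate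
11 | (3S)-8-methyl-3-Ar-nonanal | O=CC[C@H](CCCCC(C)C)c1c(OCOC)c(CC=C(C)C)c(OCOC)c(C(=O)C(C)C)c1OCOC | intermediate
12 | (3S)-8-methyl-3-Ar-nonanoic acid | OC(=O)C[C@H](CCCCC(C)C)c1c(OCOC)c(CC=C(C)C)c(OCOC)c(C(=O)C(C)C)c1OCOC | intermediate
13 | 1-[(3S)-8-methyl-3-Ar-nonanoyl]imidazole (formed in the flask) | O=C(C[C@H](CCCCC(C)C)c1c(OCOC)c(CC=C(C)C)c(OCOC)c(C(=O)C(C)C)c1OCOC)n1ccnc1 | intermediate
14 | methyl (5S)-10-methyl-3-oxo-5-Ar-undecanoate | COC(=O)CC(=O)C[C@H](CCCCC(C)C)c1c(OCOC)c(CC=C(C)C)c(OCOC)c(C(=O)C(C)C)c1OCOC | intermediate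
15 | methyl (5S)-10-methyl-2-(3-methylbut-2-en-1-yl)-3-oxo-5-Ar-undecanoate (C2 epimers) | COC(=O)C(CC=C(C)C)C(=O)C[C@H](CCCCC(C)C)c1c(OCOC)c(CC=C(C)C)c(OCOC)c(C(=O)C(C)C)c1OCOC | intermediate
16 | dilithium dianion of 15, deprotonated at C2 and C4 (formed in the flask) | [Li+].[Li+].COC([O-])=C(CC=C(C)C)C([O-])=C[C@H](CCCCC(C)C)c1c(OCOC)c(CC=C(C)C)c(OCOC)c(C(=O)C(C)C)c1OCOC | intermediate
17 | methyl (5S)-4-acetyl-10-methyl-2-(3-methylbut-2-en-1-yl)-3-oxo-5-Ar-undecanoate (C2/C4 epimers) | COC(=O)C(CC=C(C)C)C(=O)C(C(C)=O)[C@H](CCCCC(C)C)c1c(OCOC)c(CC=C(C)C)c(OCOC)c(C(=O)C(C)C)c1OCOC | intermediate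
18 | (2R)-2-methylbutanoic acid | CC[C@@H](C)C(=O)O | starting material
19 | 1-[(2R)-2-methylbutanoyl]imidazole (formed in the flask) | CC[C@@H](C)C(=O)n1ccnc1 | intermediate
20 | (2R)-N-methoxy-N,2-dimethylbutanamide | CC[C@@H](C)C(=O)N(C)OC | intermediate
21 | trilithium trianion of 17, deprotonated at C2, C4 and the acetyl methyl (formed in the flask) | [Li+].[Li+].[Li+].COC([O-])=C(CC=C(C)C)C([O-])=C([C@H](CCCCC(C)C)c1c(OCOC)c(CC=C(C)C)c(OCOC)c(C(=O)C(C)C)c1OCOC)C([O-])=C | intermediate
22 | methyl (8R)-8-methyl-4-[(1S)-6-methyl-1-Ar-heptyl]-2-(3-methylbut-2-en-1-yl)-3,5,7-trioxodecanoate (C2/C4 epimers) | CC[C@@H](C)C(=O)CC(=O)C([C@H](CCCCC(C)C)c1c(OCOC)c(CC=C(C)C)c(OCOC)c(C(=O)C(C)C)c1OCOC)C(=O)C(CC=C(C)C)C(=O)OC | intermediate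
23 | 2-[(2R)-2-methylbutanoyl]-4-(3-methylbut-2-en-1-yl)-6-[(1S)-6-methyl-1-Ar-heptyl]cyclohexane-1,3,5-trione (formed in the flask) | CC[C@@H](C)C(=O)C1C(=O)C(CC=C(C)C)C(=O)C([C@H](CCCCC(C)C)c2c(OCOC)c(CC=C(C)C)c(OCOC)c(C(=O)C(C)C)c2OCOC)C1=O | intermediate
24 | (2R)-1-{2,4,6-trihydroxy-3-(3-methylbut-2-en-1-yl)-5-[(1S)-6-methyl-1-Ar-heptyl]phenyl}-2-methylbutan-1-one | CC[C@@H](C)C(=O)c1c(O)c(CC=C(C)C)c(O)c([C@H](CCCCC(C)C)c2c(OCOC)c(CC=C(C)C)c(OCOC)c(C(=O)C(C)C)c2OCOC)c1O | intermediate
25 | CNP0279787.1 | CC[C@@H](C)C(=O)c1c(O)c(CC=C(C)C)c(O)c([C@H](CCCCC(C)C)c2c(O)c(CC=C(C)C)c(O)c(C(=O)C(C)C)c2O)c1O | target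

**Step count**
Total: 14 steps. Longest linear sequence: 11 steps (1, 2, 5, 6, 7, 8, 9, 10, 12, 13, 14).

**Steps most likely to fail**

Step 13 (ring A closure). What may go wrong: methoxide may attack the crowded, poorly enolised C3/C5 diketone and cleave the chain (retro-Claisen) faster than C6 reaches C1, or the material may rest as the pyrone from O-acylation. Both would be made worse by the C2 prenyl group next to the ester. Fallback: the closure is run on a chain without the C2 prenyl group, and that group is put on the finished ring. It sets out from 14. LiN(i-Pr)2 and N-methoxy-N-methylacetamide, as in step 10, should give methyl (5S)-4-acetyl-10-methyl-3-oxo-5-Ar-undecanoate F1. LiN(i-Pr)2 (3 equiv) and amide 20, as in step 12, should give methyl (8R)-8-methyl-4-[(1S)-6-methyl-1-Ar-heptyl]-3,5,7-trioxodecanoate F2. Mg(OMe)2 in MeOH should close it to (2R)-1-{2,4,6-trihydroxy-3-[(1S)-6-methyl-1-Ar-heptyl]phenyl}-2-methylbutan-1-one F3, which has one free position on ring A. C-prenylation of that position with prenyl bromide in 10% aq. KOH at 0 °C (ring B is fully substituted and protected) comes back to the route at 24.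

Step 12 (terminal acylation). What may go wrong: the third deprotonation may be incomplete because the ring B ketone and the hindered chain compete for base, or addition to the α-branched amide may be slow, so that proton transfer returns 17 and erodes the configuration of the acyl donor. Fallback: aldol addition and oxidation in place of acylation, setting out from 17 and 20. Amide 20 is reduced (LiAlH4, THF, −78 °C) to (2R)-2-methylbutanal F4, which is used at once as a cold solution. Trianion 21, made from 17 as in step 12, should add to F4 at −78 °C to give methyl (8R)-7-hydroxy-8-methyl-4-[(1S)-6-methyl-1-Ar-heptyl]-2-(3-methylbut-2-en-1-yl)-3,5-dioxodecanoate F5. Oxidation of the C7 carbinol with Dess–Martin periodinane (NaHCO3, CH2Cl2, 0 °C) comes back at 22.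

Step 10 (γ-acetylation). What may go wrong: deprotonation and acylation at the C4 methylene beside the bulky bridge carbon may be sluggish, with the acetamide acting as a proton source so that 15 is returned. Fallback: it sets out from 15. Dianion 16, made from 15 as in step 10, is trapped at −78 °C with acetaldehyde, a far stronger electrophile, to give methyl (5S)-4-(1-hydroxyethyl)-10-methyl-2-(3-methylbut-2-en-1-yl)-3-oxo-5-Ar-undecanoate F6. Oxidation with Dess–Martin periodinane (CH2Cl2, 0 °C) comes back at 17.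

**Further compounds**
F1 | step 13 | methyl (5S)-4-acetyl-10-methyl-3-oxo-5-Ar-undecanoate | COC(=O)CC(=O)C(C(C)=O)[C@H](CCCCC(C)C)c1c(OCOC)c(CC=C(C)C)c(OCOC)c(C(=O)C(C)C)c1OCOC
F2 | step 13 | methyl (8R)-8-methyl-4-[(1S)-6-methyl-1-Ar-heptyl]-3,5,7-trioxodecanoate | CC[C@@H](C)C(=O)CC(=O)C([C@H](CCCCC(C)C)c1c(OCOC)c(CC=C(C)C)c(OCOC)c(C(=O)C(C)C)c1OCOC)C(=O)CC(=O)OC
F3 | step 13 | (2R)-1-{2,4,6-trihydroxy-3-[(1S)-6-methyl-1-Ar-heptyl]phenyl}-2-methylbutan-1-one | CC[C@@H](C)C(=O)c1c(O)cc(O)c([C@H](CCCCC(C)C)c2c(OCOC)c(CC=C(C)C)c(OCOC)c(C(=O)C(C)C)c2OCOC)c1O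
F4 | step 12 | (2R)-2-methylbutanal | CC[C@@H](C)C=O
F5 | step 12 | methyl (8R)-7-hydroxy-8-methyl-4-[(1S)-6-methyl-1-Ar-heptyl]-2-(3-methylbut-2-en-1-yl)-3,5-dioxodecanoate | CC[C@@H](C)C(O)CC(=O)C([C@H](CCCCC(C)C)c1c(OCOC)c(CC=C(C)C)c(OCOC)c(C(=O)C(C)C)c1OCOC)C(=O)C(CC=C(C)C)C(=O)OC
F6 | step 10 | methyl (5S)-4-(1-hydroxyethyl)-10-methyl-2-(3-methylbut-2-en-1-yl)-3-oxo-5-Ar-undecanoate | COC(=O)C(CC=C(C)C)C(=O)C(C(C)O)[C@H](CCCCC(C)C)c1c(OCOC)c(CC=C(C)C)c(OCOC)c(C(=O)C(C)C)c1OCOC
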